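**Plan**
- Retrosynthesis: the C8=C9 enol lactone with the 10-OH goes back to a 9,10-epoxide beside an 8-H butenolide; the butenolide is cut at C12–C11 (and C13–OAc) to a ten-membered 2,3-allenol; the ring is cut at C7–C8 (propargylic bromide + epoxy aldehyde) and the chain at C3=C4 (Horner–Wadsworth–Emmons).
- Enabling feature: C11 sits between ring carbon C7 and the C13 methylene, one atom from the C8 oxygen, so it is the central carbon of an exocyclic allene C7=C11=C13 on a 2,3-allenol. Insertion of that allene into an alkoxycarbonyl–palladium bond on O8 closes the ring O–C12–C11–C7–C8, and the allyl terminus C13 takes acetate.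
- Forward: west aldehyde (C8–C10, C1–C3, C14) from geraniol; east phosphono-lactone (C4–C7, C11, C13, C15) from methyl succinyl chloride; union at C3=C4; lactone opened to the C15/C6 diol; ten-membered ring by indium Barbier closure (C7–C8); then the butenolide (C12 from CO); last the C8=C9 bond by epoxide opening.
- Stereochemistry: C9/C10 from Sharpless epoxidation (C10 is kept, C9–O is the later leaving group); C2 from D-proline α-aminoxylation; C6 from Ru/TsDPEN transfer hydrogenation, inverted in the Mitsunobu angeloylation; C3=C4 from the E-selective olefination on the lactone template; C8=C9 from the ring.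

Key step: step 18

Remark on numbering: names use the germacrane numbering of the target: ring C1 (CH2), C2 (CHOAc), C3=C4, C5 (CH2), C6 (CHOAng), C7, C8, C9, C10 (C(OH)CH3); C11/C12/C13 = lactone α-carbon/carbonyl/CH2OAc; C14 = methyl on C10; C15 = CH2OH on C4.
Assumption: the C8 carbinol formed in step 17 is carried as a mixture of epimers, because C8 becomes trigonal in step 19.

Step 1
Reactants: 1 geraniol
Product: 2 (2R,3R)-2,3-epoxygeraniol
Conditions: Ti(OiPr)4 (5 mol%), D-(−)-diethyl tartrate (7 mol%), tBuOOH, 4 Å MS, CH2Cl2, −20 °C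
Reagents that add atoms: tert-butyl hydroperoxide, CC(C)(C)OO
Why: Sharpless asymmetric epoxidation acts only on the allylic alcohol double bond, and the D-tartrate catalyst should give the (2R,3R)-epoxide, which sets C9 and C10 (both R).

Step 2
Reactants: 2 (2R,3R)-2,3-epoxygeraniol
Product: 3 (2R,3R)-2,3-epoxygeranyl 4-methoxybenzyl ether
Conditions: NaH, 4-MeOC6H4CH2Cl, Bu4NI (cat.), THF, 0 → 20 °C
Reagents that add atoms: 4-methoxybenzyl chloride, COc1ccc(CCl)cc1
Why: Williamson etherification masks the C8 hydroxyl as an oxidatively removable ether, alkylation of the epoxy alkoxide in THF being faster than Payne rearrangement.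

Step 3
Reactants: 3 (2R,3R)-2,3-epoxygeranyl 4-methoxybenzyl ether
Product: 5 3-[(2R,3R)-3-{[(4-methoxybenzyl)oxy]methyl}-2-methyloxiran-2-yl]propanal, via ozonide 4 (not isolated)
Conditions: O3, CH2Cl2, −78 °C (Sudan red end point); then PPh3, −78 → 20 °C
Reagents that add atoms: ozone, [O-][O+]=O
Why: Ozonolysis with reductive work-up cleaves the only alkene and unveils the C3 aldehyde, the epoxide and the anisyl ether being far less reactive toward ozone at −78 °C.

Step 4
Reactants: 6 methyl 4-chloro-4-oxobutanoate; 7 tert-butyldimethyl(prop-2-yn-1-yloxy)silane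
Product: 8 methyl 7-[(tert-butyldimethylsilyl)oxy]-4-oxohept-5-ynoate
Conditions: PdCl2(PPh3)2 (2 mol%), CuI (4 mol%), Et3N, THF, 25 °C
Reagents that add atoms: none
Why: Acyl Sonogashira coupling of the acid chloride with the terminal alkyne gives the ynone and leaves the methyl ester alone.

Step 5
Reactants: 8 methyl 7-[(tert-butyldimethylsilyl)oxy]-4-oxohept-5-ynoate
Product: 10 (5R)-5-{3-[(tert-butyldimethylsilyl)oxy]prop-1-yn-1-yl}oxolan-2-one, via hydroxy ester 9 (not isolated)
Conditions: RuCl[(R,R)-TsDPEN](p-cymene) (1 mol%), iPrOH, 25 °C; then PPTS (cat.), toluene, 60 °C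
Reagents that add atoms: none
Why: Noyori-type asymmetric transfer hydrogenation of the ynone with the (R,R)-catalyst should set the (R)-propargylic carbinol (the future C6, inverted in step 10) by catalyst control, and acid then closes the γ-lactone.

Step 6
Reactants: 10 (5R)-5-{3-[(tert-butyldimethylsilyl)oxy]prop-1-yn-1-yl}oxolan-2-one
Product: 12 diethyl [(5R)-5-{3-[(tert-butyldimethylsilyl)oxy]prop-1-yn-1-yl}-2-oxooxolan-3-yl]phosphonate (C3 epimers), via phosphonite 11 (not isolated)
Conditions: LiN(iPr)2, THF, −78 °C; ClP(OEt)2, −78 → 0 °C; then 30% H2O2, 0 °C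
Reagents that add atoms: diethyl chlorophosphite, CCOP(Cl)OCC; hydrogen peroxide, OO
Why: The lithium enolate of the lactone is phosphinylated on carbon by the trivalent phosphorus chloride and the phosphonite is oxidised in the same flask, an established route to α-phosphono lactones for Horner–Wadsworth–Emmons olefination.

Step 7
Reactants: 5 3-[(2R,3R)-3-{[(4-methoxybenzyl)oxy]methyl}-2-methyloxiran-2-yl]propanal; 12 diethyl [(5R)-5-{3-[(tert-butyldimethylsilyl)oxy]prop-1-yn-1-yl}-2-oxooxolan-3-yl]phosphonate
Product: 14 (3E,5R)-3-{(2S)-2-(anilinooxy)-3-[(2R,3R)-3-{[(4-methoxybenzyl)oxy]methyl}-2-methyloxiran-2-yl]propylidene}-5-{3-[(tert-butyldimethylsilyl)oxy]prop-1-yn-1-yl}oxolan-2-one, via anilinooxy aldehyde 13 (not isolated)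
Conditions: D-proline (20 mol%), PhNO, DMSO, 20 °C; then 12, LiCl, DBU, MeCN, 0 °C
Reagents that add atoms: nitrosobenzene, O=Nc1ccccc1
Why: Proline-catalysed α-aminoxylation (enamine attack on the oxygen of nitrosobenzene, directed by the carboxylic acid of D-proline) should set C2 as S, and the labile aldehyde is trapped at once in a Masamune–Roush Horner–Wadsworth–Emmons olefination that places the lactone carbonyl trans to C2, so C5 ends up cis to C2 across C3=C4.

Step 8
Reactants: 14 the (3E,5R)-alkylidene lactone
Product: 15 seco-diol (2S,3E,6R,9R,10R) with C15H2OH and 6-OH free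
Conditions: iBu2AlH (5 equiv), CH2Cl2, −78 → −20 °C; aq. KNaC4H4O6
Reagents that add atoms: none
Why: Hydride reduction of the α-alkylidene lactone to the allylic alcohol level opens the template to the C15/C6 diol with the alkene geometry retained, before any ester is present in the molecule.

Step 9
Reactants: 15 seco-diol
Product: 16 15-O-tert-butyldiphenylsilyl ether of 15
Conditions: tBuPh2SiCl (1.05 equiv), imidazole, CH2Cl2, 0 °C
Reagents that add atoms: tert-butyl(chloro)diphenylsilane, CC(C)(C)[Si](Cl)(c1ccccc1)c1ccccc1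
Why: Silylation with the bulky chloride should be selective for the primary allylic C15 hydroxyl over the secondary propargylic C6 hydroxyl.

Step 10
Reactants: 16 15-O-silyl ether with free (6R)-OH
Product: 17 (6S)-6-O-angelate of 16
Conditions: angelic acid, PPh3, DIAD, THF, 0 → 20 °C
Reagents that add atoms: angelic acid, C/C=C(/C)C(=O)O
Why: Mitsunobu esterification inverts C6 from R to the S configuration of the target by SN2 displacement and brings in the angelate without an activated acyl species, so the Z alkene of the acid and the N–H of the anilinooxy group are not put at risk.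

Step 11
Reactants: 17 (6S)-angelate carrying the 2-anilinooxy group
Product: 18 (2S)-2-hydroxy compound
Conditions: Zn dust, AcOH/THF (1:4), 0 °C
Reagents that add atoms: none
Why: Zinc in acetic acid cleaves the weak N–O bond reductively and frees the C2 hydroxyl without affecting the alkyne, the angelate or the silyl ethers.

Step 12
Reactants: 18 (2S)-2-hydroxy compound
Product: 19 2-O-acetate of 18
Conditions: Ac2O, pyridine, DMAP (cat.), CH2Cl2, 0 → 20 °C
Reagents that add atoms: acetic anhydride, CC(=O)OC(C)=O
Why: Standard acylation of the only free hydroxyl installs the C2 acetate of the target.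

Step 13
Reactants: 19 2-O-acetate
Product: 20 13-hydroxy compound (propargylic alcohol)
Conditions: HF·pyridine, pyridine, THF, 0 °C
Reagents that add atoms: none
Why: Buffered HF·pyridine should cleave the primary tert-butyldimethylsilyl ether at C13 much faster than the tert-butyldiphenylsilyl ether at C15, and it spares the trisubstituted epoxide.

Step 14
Reactants: 20 13-hydroxy compound
Product: 21 13-bromide (propargylic bromide)
Conditions: CBr4, PPh3, 2,6-lutidine, CH2Cl2, 0 °C
Reagents that add atoms: carbon tetrabromide, BrC(Br)(Br)Br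
Why: Appel bromination converts the propargylic alcohol into the bromide under neutral conditions that the epoxide and the esters tolerate.

Step 15
Reactants: 21 13-bromide
Product: 22 8-hydroxy compound (2,3-epoxy alcohol)
Conditions: DDQ, CH2Cl2/pH 7 phosphate buffer (10:1), 0 °C
Reagents that add atoms: none
Why: Oxidative cleavage of the 4-methoxybenzyl ether with DDQ frees the C8 hydroxyl under conditions to which the propargylic bromide is inert.

Step 16
Reactants: 22 8-hydroxy compound
Product: 23 8-aldehyde (9,10-epoxy aldehyde carrying the 13-bromide)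
Conditions: Dess–Martin periodinane, NaHCO3, CH2Cl2, 0 → 20 °C
Reagents that add atoms: none
Why: Dess–Martin oxidation gives the epoxy aldehyde under buffered conditions that leave the epoxide and the bromide untouched.

Step 17
Reactants: 23 8-aldehyde
Product: 24 ten-membered 2,3-allenol (7-vinylidene, 8-OH as both epimers)
Conditions: indium powder (3 equiv), NaI (2 equiv), DMF, 25 °C, slow addition of 23 (final 2 mM); aq. NH4Cl
Reagents that add atoms: none
Why: Intramolecular Barbier reaction: indium inserts into the propargylic C13–Br bond and the propargylindium adds to the aldehyde through its γ-carbon C7 (SE2'), as γ-substituted propargyl bromides do, which closes the ten-membered ring by the C7–C8 bond and leaves the allene C7=C11=C13 next to the C8 hydroxyl; the new C8 centre is not controlled and does not need to be.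

Step 18
Reactants: 24 ten-membered 2,3-allenol
Product: 25 13-acetoxy-7(11)-en-12,8-olide with the 9,10-epoxide kept (8-H, both epimers)
Conditions: Pd(OAc)2 (10 mol%), 1,4-benzoquinone (2 equiv), LiOAc (2 equiv), AcOH (5 equiv), CO (1 atm), THF, 25 °C
Reagents that add atoms: carbon monoxide, [C-]#[O+]; acetic acid, CC(=O)O
Why: Proposed new method: the C8 hydroxyl, CO and Pd(OAc)2 should give an alkoxycarbonyl complex of divalent palladium whose acyl carbon C12 adds to the central allene carbon C11 by syn migratory insertion of the C11=C13 π bond, so that the C12–C11 bond closes the butenolide and palladium is left on the C13–C11–C7 allyl system; benzoquinone-assisted attack of acetate at C13 then releases the product and zerovalent palladium, which benzoquinone and AcOH return to Pd(OAc)2. The closest known reaction type is the chloride-terminated oxidative cyclocarbonylation of 2,3-allenols with PdCl2 and CuCl2, which gives 3-(chloromethyl)butenolides through the same insertion, together with the benzoquinone-mediated acetoxylation of allylpalladium intermediates known from diene 1,4-diacetoxylation; only the terminating nucleophile and the oxidant are changed. The five-membered ring O–C12–C11–C7–C8 closes in the 5-exo mode with respect to the C11=C13 bond, and C7=C11 stays inside the ring as the tetrasubstituted alkene. No stereocentre is created; C8 stays a mixture and C2, C6, C9 and C10 are not touched. The step needs capture of the allyl intermediate at C13 and not at C7, which the unhindered primary terminus and the conjugation of the resulting C7=C11 bond with the lactone carbonyl should secure, and it needs alkoxycarbonylation to outrun direct oxypalladation of the allene by the hydroxyl, which the CO atmosphere should secure as in the chloride-terminated precedent. The chloride-free, acetate-buffered medium is chosen so that the epoxide and the esters survive.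

Step 19
Reactants: 25 13-acetoxy-7(11)-en-12,8-olide with 9,10-epoxide
Product: 26 15-O-tert-butyldiphenylsilyl ether of the target
Conditions: DBU (1.2 equiv), Bu4NOAc (2 equiv), MeCN, −20 → 0 °C
Reagents that add atoms: none
Why: E1cB elimination: deprotonation of the acidic γ-hydrogen at C8 gives the furanolate-type dienolate, which expels the epoxide oxygen from C9, forms the C8=C9 enol lactone and frees the C10 tertiary alcohol with its configuration untouched; the ten-membered ring should hold C10 on the C7 side (8E), and the added acetate makes any loss of the C13 acetate from the same anion degenerate.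

Step 20
Reactants: 26 15-O-tert-butyldiphenylsilyl ether of the target
Product: 27 target, CNP0165707.1
Conditions: HF·pyridine, pyridine, THF, 0 → 20 °C
Reagents that add atoms: none
Why: Buffered fluoride-mediated desilylation cleaves the remaining silyl ether without touching the three esters, the enol lactone or the tertiary allylic alcohol.

**Compound list**
1 | geraniol, (2E)-3,7-dimethylocta-2,6-dien-1-ol | CC(C)=CCC/C(C)=C/CO | starting material
2 | (2R,3R)-2,3-epoxygeraniol, [(2R,3R)-3-methyl-3-(4-methylpent-3-en-1-yl)oxiran-2-yl]methanol | C[C@]1(CCC=C(C)C)O[C@@H]1CO | intermediate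
3 | (2R,3R)-2-{[(4-methoxybenzyl)oxy]methyl}-3-methyl-3-(4-methylpent-3-en-1-yl)oxirane | C[C@]1(CCC=C(C)C)O[C@@H]1COCc1ccc(OC)cc1 | intermediate
4 | ozonide of 3: 3,3-dimethyl-5-{2-[(2R,3R)-3-{[(4-methoxybenzyl)oxy]methyl}-2-methyloxiran-2-yl]ethyl}-1,2,4-trioxolane (trioxolane C5 unassigned) | CC1(C)OOC(CC[C@@]2(C)O[C@@H]2COCc2ccc(OC)cc2)O1 | intermediate
5 | 3-[(2R,3R)-3-{[(4-methoxybenzyl)oxy]methyl}-2-methyloxiran-2-yl]propanal | O=CCC[C@@]1(C)O[C@@H]1COCc1ccc(OC)cc1 | intermediate
6 | methyl 4-chloro-4-oxobutanoate | COC(=O)CCC(Cl)=O | starting material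
7 | tert-butyldimethyl(prop-2-yn-1-yloxy)silane | C#CCO[Si](C)(C)C(C)(C)C | starting material
8 | methyl 7-[(tert-butyldimethylsilyl)oxy]-4-oxohept-5-ynoate | COC(=O)CCC(=O)C#CCO[Si](C)(C)C(C)(C)C | intermediate
9 | methyl (4R)-7-[(tert-butyldimethylsilyl)oxy]-4-hydroxyhept-5-ynoate | COC(=O)CC[C@@H](O)C#CCO[Si](C)(C)C(C)(C)C | intermediate
10 | (5R)-5-{3-[(tert-butyldimethylsilyl)oxy]prop-1-yn-1-yl}oxolan-2-one | O=C1CC[C@H](C#CCO[Si](C)(C)C(C)(C)C)O1 | intermediate
11 | diethyl [(5R)-5-{3-[(tert-butyldimethylsilyl)oxy]prop-1-yn-1-yl}-2-oxooxolan-3-yl]phosphonite (C3 epimers) | CCOP(OCC)C1C[C@H](C#CCO[Si](C)(C)C(C)(C)C)OC1=O | intermediate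
12 | diethyl [(5R)-5-{3-[(tert-butyldimethylsilyl)oxy]prop-1-yn-1-yl}-2-oxooxolan-3-yl]phosphonate (C3 epimers) | CCOP(=O)(OCC)C1C[C@H](C#CCO[Si](C)(C)C(C)(C)C)OC1=O | intermediate
13 | (2S)-2-(anilinooxy)-3-[(2R,3R)-3-{[(4-methoxybenzyl)oxy]methyl}-2-methyloxiran-2-yl]propanal | O=C[C@@H](ONc1ccccc1)C[C@@]1(C)O[C@@H]1COCc1ccc(OC)cc1 | intermediate
14 | (3E,5R)-3-{(2S)-2-(anilinooxy)-3-[(2R,3R)-3-{[(4-methoxybenzyl)oxy]methyl}-2-methyloxiran-2-yl]propylidene}-5-{3-[(tert-butyldimethylsilyl)oxy]prop-1-yn-1-yl}oxolan-2-one | O=C1O[C@@H](C#CCO[Si](C)(C)C(C)(C)C)C/C1=C\[C@@H](ONc1ccccc1)C[C@@]1(C)O[C@@H]1COCc1ccc(OC)cc1 | intermediate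
15 | seco-diol (2S,3E,6R,9R,10R): open chain C8 to C13 with 8-O-(4-methoxybenzyl), 9,10-epoxide, 2-anilinooxy, C15H2OH on C4, 6-OH, C7≡C11 triple bond, 13-O-tert-butyldimethylsilyl | OC/C(=C/[C@@H](ONc1ccccc1)C[C@@]1(C)O[C@@H]1COCc1ccc(OC)cc1)C[C@@H](O)C#CCO[Si](C)(C)C(C)(C)C | intermediate
16 | 15-O-tert-butyldiphenylsilyl ether of 15 (6R-OH free) | CC(C)(C)[Si](c1ccccc1)(c1ccccc1)OC/C(=C/[C@@H](ONc1ccccc1)C[C@@]1(C)O[C@@H]1COCc1ccc(OC)cc1)C[C@@H](O)C#CCO[Si](C)(C)C(C)(C)C | intermediate
17 | (6S)-6-O-angelate of 16, the (Z)-2-methylbut-2-enoate with C6 inverted | CC(C)(C)[Si](c1ccccc1)(c1ccccc1)OC/C(=C/[C@@H](ONc1ccccc1)C[C@@]1(C)O[C@@H]1COCc1ccc(OC)cc1)C[C@H](OC(=O)/C(C)=C\C)C#CCO[Si](C)(C)C(C)(C)C | intermediate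
18 | (2S)-2-hydroxy compound from 17 | CC(C)(C)[Si](c1ccccc1)(c1ccccc1)OC/C(=C/[C@@H](O)C[C@@]1(C)O[C@@H]1COCc1ccc(OC)cc1)C[C@H](OC(=O)/C(C)=C\C)C#CCO[Si](C)(C)C(C)(C)C | intermediate
19 | 2-O-acetate of 18 | CC(C)(C)[Si](c1ccccc1)(c1ccccc1)OC/C(=C/[C@@H](OC(C)=O)C[C@@]1(C)O[C@@H]1COCc1ccc(OC)cc1)C[C@H](OC(=O)/C(C)=C\C)C#CCO[Si](C)(C)C(C)(C)C | intermediate
20 | 13-hydroxy compound (propargylic alcohol) from 19 | CC(C)(C)[Si](c1ccccc1)(c1ccccc1)OC/C(=C/[C@@H](OC(C)=O)C[C@@]1(C)O[C@@H]1COCc1ccc(OC)cc1)C[C@H](OC(=O)/C(C)=C\C)C#CCO | intermediate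
21 | 13-bromide (propargylic bromide) from 20 | CC(C)(C)[Si](c1ccccc1)(c1ccccc1)OC/C(=C/[C@@H](OC(C)=O)C[C@@]1(C)O[C@@H]1COCc1ccc(OC)cc1)C[C@H](OC(=O)/C(C)=C\C)C#CCBr | intermediate
22 | 8-hydroxy compound (2,3-epoxy alcohol) from 21 | CC(C)(C)[Si](c1ccccc1)(c1ccccc1)OC/C(=C/[C@@H](OC(C)=O)C[C@@]1(C)O[C@@H]1CO)C[C@H](OC(=O)/C(C)=C\C)C#CCBr | intermediate
23 | 8-aldehyde: 9,10-epoxy aldehyde with the 13-bromide (geometry at C9 and C10 as in 22) | CC(C)(C)[Si](c1ccccc1)(c1ccccc1)OC/C(=C/[C@@H](OC(C)=O)C[C@@]1(C)O[C@@H]1C=O)C[C@H](OC(=O)/C(C)=C\C)C#CCBr | intermediate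
24 | ten-membered 2,3-allenol: ring C1 to C10 closed by C7–C8, 7-vinylidene (C7=C11=C13H2), 8-OH (both epimers), (9R,10R)-epoxide, (2S)-OAc, 3E, (6S)-O-angelate, 15-O-tert-butyldiphenylsilyl | C=C=C1C(O)[C@H]2O[C@]2(C)C[C@H](OC(C)=O)/C=C(CO[Si](c2ccccc2)(c2ccccc2)C(C)(C)C)\C[C@@H]1OC(=O)/C(C)=C\C | intermediate
25 | 13-acetoxy-7(11)-en-12,8-olide: butenolide fused at C7–C8 (8-H, both epimers), 9,10-epoxide kept, (2S)-OAc, (6S)-O-angelate, 15-O-tert-butyldiphenylsilyl | C/C=C(/C)C(=O)O[C@H]1C/C(CO[Si](c2ccccc2)(c2ccccc2)C(C)(C)C)=C\[C@@H](OC(C)=O)C[C@@]3(C)O[C@@H]3C2OC(=O)C(COC(C)=O)=C12 | intermediate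
26 | 15-O-tert-butyldiphenylsilyl ether of the target, (2S,3E,6S,8E,10R) | C/C=C(/C)C(=O)O[C@H]1C/C(CO[Si](c2ccccc2)(c2ccccc2)C(C)(C)C)=C\[C@@H](OC(C)=O)C[C@@](C)(O)/C=C2/OC(=O)C(COC(C)=O)=C21 | intermediate
27 | CNP0165707.1, (2S,3E,6S,8E,10R)-2,13-diacetoxy-6-[(Z)-2-methylbut-2-enoyloxy]-10,15-dihydroxygermacra-3,7(11),8-trien-12,8-olide | C/C=C(/C)C(=O)O[C@H]1C/C(CO)=C\[C@@H](OC(C)=O)C[C@@](C)(O)/C=C2/OC(=O)C(COC(C)=O)=C21 | target

**Step count and risks**
Total steps: 20. Longest linear sequence: 17 steps (steps 1–3 and 7–20, from geraniol).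

Steps most likely to fail:

1. Step 18 (labelled step). The hydroxyl may add directly to the palladium-activated allene instead of being carbonylated, acetate may capture the allyl intermediate at C7, or the epoxide may open under the acidic medium. Fallback with known chemistry: setting out from 24, the established chloride-terminated cyclocarbonylation of 2,3-allenols (PdCl2 cat., CuCl2, CO 1 atm, THF, propylene oxide as HCl scavenger) should give the 13-chloromethyl butenolide F1. SN2 displacement of the allylic chloride with CsOAc in DMF at 20 °C then comes back to the route at 25.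

2. Step 17. The chain may oligomerise instead of closing, the organoindium may react through its allenyl form to give the twelve-membered homopropargylic alcohol, or it may lose the C6 angelate by 1,4-elimination. Fallback: setting out from 23, Finkelstein exchange (NaI, acetone) should give the propargylic iodide F2, which is cyclised in a Nozaki–Hiyama–Kishi-type reaction with CrCl2 in THF at high dilution. This replaces the reaction at a metal surface by a homogeneous propargylchromium species that binds the aldehyde oxygen and adds through a closed six-membered transition state; it still forms the same C7–C8 bond. It comes back to the route at 24.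

3. Step 19. The dienolate may expel the C13 acetate instead of the epoxide oxygen, or the ring may deliver the other C8=C9 geometry. Fallback: setting out from 25, soft enolisation with Me3SiOTf and Et3N in CH2Cl2 at −78 °C should give the 2-(trimethylsilyloxy)furan F3. In F3 the silyl triflate activates the epoxide oxygen, so the C9–O bond opens in a vinylogous elimination without a free anion and gives the 10-O-trimethylsilyl ether F4. F4 is taken through the conditions of step 20, which remove both silyl groups, and the route is rejoined at 27.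

**Further compounds**
F1 | step 18 | 13-chloromethyl butenolide, the analogue of 25 with Cl in place of the C13 acetate | C/C=C(/C)C(=O)O[C@H]1C/C(CO[Si](c2ccccc2)(c2ccccc2)C(C)(C)C)=C\[C@@H](OC(C)=O)C[C@@]3(C)O[C@@H]3C2OC(=O)C(CCl)=C12
F2 | step 17 | propargylic iodide, the analogue of 23 with I in place of Br | CC(C)(C)[Si](c1ccccc1)(c1ccccc1)OC/C(=C/[C@@H](OC(C)=O)C[C@@]1(C)O[C@@H]1C=O)C[C@H](OC(=O)/C(C)=C\C)C#CCI
F3 | step 19 | 2-(trimethylsilyloxy)furan derived from 25 | C/C=C(/C)C(=O)O[C@H]1C/C(CO[Si](c2ccccc2)(c2ccccc2)C(C)(C)C)=C\[C@@H](OC(C)=O)C[C@@]3(C)O[C@@H]3c2oc(O[Si](C)(C)C)c(COC(C)=O)c12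
F4 | step 19 | 10-O-trimethylsilyl ether of 26 | C/C=C(/C)C(=O)O[C@H]1C/C(CO[Si](c2ccccc2)(c2ccccc2)C(C)(C)C)=C\[C@@H](OC(C)=O)C[C@@](C)(O[Si](C)(C)C)/C=C2/OC(=O)C(COC(C)=O)=C21
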